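**Retrosynthetic overview**
1. The target is the C2-symmetric head-to-head [2+2] dimer of chloranthalactone A (14), so the cyclobutane is formed last by photodimerisation of the C8=C9 bond.
2. The butenolide of 14 comes from the 1,2-dione 11 and the phosphorus ylide 12 (Wittig olefination, then enol-lactonisation).
3. The cyclopropane and the five-membered ring are made together by intramolecular carbenoid cyclopropanation of diazoketone 8 (vinyl on C10, diazoacetyl on C5); C4 is then methylenated.
4. The six-membered ring comes first: a catalytic asymmetric Diels–Alder reaction of 2,3-bis(silyloxy)butadiene 4 with (E)-2-methyl-4-oxopent-2-enal 2 sets C10 (quaternary) and C5.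
5. Ring order: cyclohexene, then cyclopentanone plus cyclopropane, then butenolide, then cyclobutane.

Assumption: the SMILES is read as chloranthalactone F; positions are given in lindenane numbering (C1–C15), and the catalyst enantiomer in step 3 is the one that attacks the Re,Re face of 2 (assigned by a test reaction).

**Step 1**
Reactants: 1 4-methylpent-3-en-2-one
Product: 2 (2E)-2-methyl-4-oxopent-2-enal
Conditions: SeO2 (1.1 equiv), dioxane/H2O, 95 °C; distillation
Reagents that add atoms: selenium dioxide, O=[Se]=O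
Why: Allylic (Riley-type) SeO2 oxidation by ene reaction and [2,3]-shift takes the methyl group trans to the acyl group to the aldehyde, which gives the E-enal.

**Step 2**
Reactants: 3 butane-2,3-dione
Product: 4 2,3-bis[(tert-butyldimethylsilyl)oxy]buta-1,3-diene
Conditions: TBSOTf (2.2 equiv), Et3N, CH2Cl2, 0 °C to rt
Reagents that add atoms: tert-butyldimethylsilyl trifluoromethanesulfonate, CC(C)(C)[Si](C)(C)OS(=O)(=O)C(F)(F)F
Why: Double soft enolisation and O-silylation of a 1,2-diketone gives the bis(silyl enol ether) diene.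

**Step 3**
Reactants: 2 (2E)-2-methyl-4-oxopent-2-enal; 4 2,3-bis[(tert-butyldimethylsilyl)oxy]buta-1,3-diene
Product: 5 (1R,6R)-6-acetyl-3,4-bis[(tert-butyldimethylsilyl)oxy]-1-methylcyclohex-3-ene-1-carbaldehyde
Conditions: IDPi Brønsted acid (BINOL-derived imidodiphosphorimidate, 3,3'-Ar = 3,5-(CF3)2C6H3, N-triflyl core; 3 mol %, used as whichever enantiomer delivers (1R,6R)-5), 4 (1.5 equiv), PhMe, −60 °C
Reagents that add atoms: none
Why: Proposed new method: a confined chiral imidodiphosphorimidate acid (which the silyl enol ether can convert in situ into its silylium ion pair) binds the aldehyde oxygen of the s-trans enal, lowers the LUMO of the doubly activated trisubstituted alkene and leaves only its Re,Re face open to the symmetrical diene (no regiochemistry, no endo/exo issue), so a concerted [4+2] sets the quaternary C10 and C5 together and carries the E geometry into the trans CHO/acetyl relationship; the closest known reactions are chiral N-triflylphosphoramide-catalysed Diels–Alder reactions of enones with 2-silyloxydienes and IDPi/silylium-catalysed Diels–Alder reactions of enoates, none shown for an α-branched 4-oxo-enal, a 2,3-bis(silyloxy)diene or quaternary-centre formation.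

**Step 4**
Reactants: 5 (1R,6R)-6-acetyl-3,4-bis[(tert-butyldimethylsilyl)oxy]-1-methylcyclohex-3-ene-1-carbaldehyde
Product: 6 1-[(1R,6S)-3,4-bis[(tert-butyldimethylsilyl)oxy]-6-ethenyl-6-methylcyclohex-3-en-1-yl]ethan-1-one
Conditions: Ph3PCH3Br, KHMDS (1.05 equiv ylide), THF, −78 to 0 °C
Reagents that add atoms: methyltriphenylphosphonium bromide, C[P+](c1ccccc1)(c1ccccc1)c1ccccc1.[Br-]
Why: Wittig methylenation is chemoselective for the non-enolisable aldehyde over the methyl ketone at low temperature; no stereocentre is touched (the 6S descriptor is a CIP priority change only).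

**Step 5**
Reactants: 6 1-[(1R,6S)-3,4-bis[(tert-butyldimethylsilyl)oxy]-6-ethenyl-6-methylcyclohex-3-en-1-yl]ethan-1-one
Product: 8 2-diazo-1-[(1R,6S)-3,4-bis[(tert-butyldimethylsilyl)oxy]-6-ethenyl-6-methylcyclohex-3-en-1-yl]ethan-1-one, via trifluoroacetyl diketone 7 (not isolated)
Conditions: LiHMDS, THF, −78 °C; CF3CO2CH2CF3; then MsN3, Et3N, H2O (1 equiv), MeCN, rt
Reagents that add atoms: 2,2,2-trifluoroethyl trifluoroacetate, O=C(OCC(F)(F)F)C(F)(F)F (its CF3CO group is carried only by 7); methanesulfonyl azide, CS(=O)(=O)N=[N+]=[N-]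
Why: Detrifluoroacetylative diazo transfer (Danheiser type): kinetic deprotonation occurs at the methyl group, not at the hindered C5 methine, so C5 keeps its configuration and the silyl enol ethers survive.

**Step 6**
Reactants: 8 2-diazo-1-[(1R,6S)-3,4-bis[(tert-butyldimethylsilyl)oxy]-6-ethenyl-6-methylcyclohex-3-en-1-yl]ethan-1-one
Product: 9 (1S,2R,4S,6R)-8,9-bis[(tert-butyldimethylsilyl)oxy]-1-methyltricyclo[4.4.0.0^2,4]dec-8-en-5-one
Conditions: Cu(acac)2 (5 mol %), PhMe, 90 °C, slow addition of 8
Reagents that add atoms: none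
Why: Intramolecular copper-carbenoid cyclopropanation of the adjacent vinyl group: the trans (diequatorial) tether can close only to the trans-fused bicyclo[3.1.0]hexanone, and the chair-like array C10–C1–C2···C3–C4–C5 puts the new CH2 (C2) on the face of the angular methyl, which sets C1 (R) and C3 (S); the tetrasubstituted enediol ether is geometrically out of reach.

**Step 7**
Reactants: 9 (1S,2R,4S,6R)-8,9-bis[(tert-butyldimethylsilyl)oxy]-1-methyltricyclo[4.4.0.0^2,4]dec-8-en-5-one
Product: 10 (1S,2R,4S,6S)-8,9-bis[(tert-butyldimethylsilyl)oxy]-1-methyl-5-methylidenetricyclo[4.4.0.0^2,4]dec-8-ene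
Conditions: Cp2TiMe2 (2.5 equiv), PhMe, 70 °C, dark
Reagents that add atoms: dimethyltitanocene, C[Ti](C)(C1C=CC=C1)C1C=CC=C1
Why: Petasis methylenation is non-basic, so the epimerisable C5–H next to the ketone is not disturbed and the silyl enol ethers are tolerated (the 6S descriptor is a CIP change only).

**Step 8**
Reactants: 10 (1S,2R,4S,6S)-8,9-bis[(tert-butyldimethylsilyl)oxy]-1-methyl-5-methylidenetricyclo[4.4.0.0^2,4]dec-8-ene
Product: 11 (1S,2R,4S,6S)-1-methyl-5-methylidenetricyclo[4.4.0.0^2,4]decane-8,9-dione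
Conditions: Br2 (1.0 equiv, titrated), CH2Cl2, −78 °C
Reagents that add atoms: none
Why: Bromine oxidation of an acyloin-type ene-1,2-diol bis(silyl ether) to the 1,2-dione (bromonium capture, loss of two silyl bromides); the tetrasubstituted dioxy-alkene reacts at −78 °C far faster than the 1,1-disubstituted alkene, and no stereocentre changes.

**Step 9**
Reactants: 11 (1S,2R,4S,6S)-1-methyl-5-methylidenetricyclo[4.4.0.0^2,4]decane-8,9-dione; 12 ethyl 2-(triphenyl-λ5-phosphanylidene)propanoate
Product: 14 chloranthalactone A, via hydroxy dienoate 13 (not isolated)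
Conditions: 12 (2.5 equiv), PhMe, 90 °C
Reagents that add atoms: none
Why: Wittig olefination of a 1,2-dione with an ester-stabilised ylide followed by enol-lactonisation (a known route to γ-alkylidene butenolides): the ylide attacks the C7 carbonyl, which is open to axial approach, rather than C8, which is screened by the 1,3-diaxial C14 methyl (the bias that makes C3 more reactive than C2 in steroid 2,3-diones), and the Z-ester is trapped by the C8 enol.

**Step 10**
Reactants: 14 chloranthalactone A (two molecules)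
Product: 15 chloranthalactone F
Conditions: hν (medium-pressure Hg lamp, Pyrex, λ > 300 nm), hexane (0.2 M), rt, Ar
Reagents that add atoms: none
Why: [2+2] photodimerisation of the C8=C9 bond of the γ-alkylidene butenolide, known for this compound: both molecules react on the α face (anti to the axial C14 methyl), C9–C9' bonding first gives the oxygen- and butenolide-stabilised 1,4-diradical, and closure gives the C2-symmetric head-to-head anti dimer with C8, C9, C8' and C9' set.

**Compound list**
1 | 4-methylpent-3-en-2-one (mesityl oxide) | CC(=O)C=C(C)C | starting material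
2 | (2E)-2-methyl-4-oxopent-2-enal | CC(=O)/C=C(\C)C=O | intermediate
3 | butane-2,3-dione | CC(=O)C(C)=O | starting material
4 | 2,3-bis[(tert-butyldimethylsilyl)oxy]buta-1,3-diene | C=C(O[Si](C)(C)C(C)(C)C)C(=C)O[Si](C)(C)C(C)(C)C | intermediate
5 | (1R,6R)-6-acetyl-3,4-bis[(tert-butyldimethylsilyl)oxy]-1-methylcyclohex-3-ene-1-carbaldehyde (CHO and acetyl trans) | O=C[C@]1(C)CC(O[Si](C)(C)C(C)(C)C)=C(O[Si](C)(C)C(C)(C)C)C[C@H]1C(C)=O | intermediate
6 | 1-[(1R,6S)-3,4-bis[(tert-butyldimethylsilyl)oxy]-6-ethenyl-6-methylcyclohex-3-en-1-yl]ethan-1-one | C=C[C@]1(C)CC(O[Si](C)(C)C(C)(C)C)=C(O[Si](C)(C)C(C)(C)C)C[C@H]1C(C)=O | intermediate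
7 | 1-[(1R,6S)-3,4-bis[(tert-butyldimethylsilyl)oxy]-6-ethenyl-6-methylcyclohex-3-en-1-yl]-4,4,4-trifluorobutane-1,3-dione (formed in the flask in step 5) | C=C[C@]1(C)CC(O[Si](C)(C)C(C)(C)C)=C(O[Si](C)(C)C(C)(C)C)C[C@H]1C(=O)CC(=O)C(F)(F)F | intermediate
8 | 2-diazo-1-[(1R,6S)-3,4-bis[(tert-butyldimethylsilyl)oxy]-6-ethenyl-6-methylcyclohex-3-en-1-yl]ethan-1-one | C=C[C@]1(C)CC(O[Si](C)(C)C(C)(C)C)=C(O[Si](C)(C)C(C)(C)C)C[C@H]1C(=O)C=[N+]=[N-] | intermediate
9 | (1S,2R,4S,6R)-8,9-bis[(tert-butyldimethylsilyl)oxy]-1-methyltricyclo[4.4.0.0^2,4]dec-8-en-5-one (trans-fused 5/6, cyclopropane CH2 syn to the angular methyl) | O=C1[C@H]2C[C@H]2[C@@]2(C)[C@H]1CC(O[Si](C)(C)C(C)(C)C)=C(O[Si](C)(C)C(C)(C)C)C2 | intermediate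
10 | (1S,2R,4S,6S)-8,9-bis[(tert-butyldimethylsilyl)oxy]-1-methyl-5-methylidenetricyclo[4.4.0.0^2,4]dec-8-ene | C=C1[C@H]2C[C@H]2[C@@]2(C)[C@H]1CC(O[Si](C)(C)C(C)(C)C)=C(O[Si](C)(C)C(C)(C)C)C2 | intermediate
11 | (1S,2R,4S,6S)-1-methyl-5-methylidenetricyclo[4.4.0.0^2,4]decane-8,9-dione (drawn as the diketone; present largely as its enols) | C=C1[C@H]2C[C@H]2[C@@]2(C)[C@H]1CC(=O)C(=O)C2 | intermediate
12 | ethyl 2-(triphenyl-λ5-phosphanylidene)propanoate | CCOC(=O)C(C)=P(c1ccccc1)(c1ccccc1)c1ccccc1 | starting material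
13 | ethyl (2Z)-2-[(1S,2R,4S,6S)-9-hydroxy-1-methyl-5-methylidenetricyclo[4.4.0.0^2,4]dec-9-en-8-ylidene]propanoate (formed in the flask in step 9) | C=C1[C@H]2C[C@H]2[C@@]2(C)[C@H]1C/C(=C(\C)C(=O)OCC)C(O)=C2 | intermediate
14 | chloranthalactone A, (1R,3S,5S,10S)-lindena-4(15),7(11),8-trien-12,8-olide | C=C1[C@H]2C[C@H]2[C@@]2(C)[C@H]1CC1=C(C)C(=O)OC1=C2 | intermediate
15 | chloranthalactone F (head-to-head anti [2+2] dimer of 14 through C8–C8' and C9–C9', both units joined on their α faces) | C=C1[C@H]2C[C@H]2[C@@]2(C)[C@H]1CC1=C(C)C(=O)O[C@]13[C@H]2[C@H]1[C@@]2(C)[C@@H]4C[C@@H]4C(=C)[C@@H]2CC2=C(C)C(=O)O[C@@]213 | target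

**Step count**
Total: 10 steps. Longest linear sequence: 9 steps (1, 3, 4, 5, 6, 7, 8, 9, 10; step 2 runs in parallel).

**Steps most likely to fail, with fallbacks**

Step 3 (the proposed new Diels–Alder reaction; risks are two competing Lewis-basic sites on 2, low ee, or acid-induced loss of the silyl groups). The fallback uses only established reaction types, sets out from diene 4 and comes back at 6. Diene 4 is combined with purchased ethyl (2E)-3-methyl-4-oxobut-2-enoate F1, which has a single aldehyde binding site. The catalyst is a proline-derived cationic oxazaborolidine activated by Tf2NH (CH2Cl2, −78 °C), a catalyst class documented for α-methyl enals and for 2-silyloxydienes. This gives ethyl (1R,6R)-3,4-bis[(tert-butyldimethylsilyl)oxy]-6-formyl-6-methylcyclohex-3-ene-1-carboxylate F2. Wittig methylenation (Ph3P=CH2) gives the vinyl ester F3. iPrMgCl with MeNHOMe·HCl converts the ester into the Weinreb amide F4, and MeMgBr then gives methyl ketone 6.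

Step 8 (bromine must discriminate the enediol ether from the exocyclic alkene next to the cyclopropane, and dione 11 is sensitive). The fallback changes the order so that no other alkene is present during the oxidation; it sets out from 9 and comes back at 14. Ketone 9 is oxidised with Br2 (CH2Cl2, −78 °C) to (1S,2R,4S,6R)-1-methyltricyclo[4.4.0.0^2,4]decane-5,8,9-trione F5. Ylide 12 (PhMe, 90 °C) does not touch the hindered cyclopropyl ketone and gives, through the open Z-hydroxy dienoate F6, the keto lactone 4-oxo-15-norchloranthalactone A F7. Ketone-selective Petasis methylenation (Cp2TiMe2, 1.2 equiv, 60 °C; ketones react before lactones) then gives 14.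

Step 9 (regiochemistry C7 versus C8, alkene geometry, and low reactivity of the enolised dione towards the stabilised ylide). The fallback replaces the intermolecular Wittig by an intramolecular Horner–Wadsworth–Emmons reaction, in which the ring enforces the geometry and the site is fixed by which enol oxygen is acylated. It sets out from 11 and comes back at 14. Dione 11 is O-acylated on its C8 enol with 2-(diethoxyphosphoryl)propanoic acid (DCC, DMAP, CH2Cl2) to give (1S,2R,4S,6S)-1-methyl-5-methylidene-8-oxotricyclo[4.4.0.0^2,4]dec-9-en-9-yl 2-(diethoxyphosphoryl)propanoate F8. LiCl and DBU in MeCN then close the butenolide onto the C7 ketone to give 14.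

**Further compounds**
F1 | step 3 | ethyl (2E)-3-methyl-4-oxobut-2-enoate (purchased) | CCOC(=O)/C=C(\C)C=O
F2 | step 3 | ethyl (1R,6R)-3,4-bis[(tert-butyldimethylsilyl)oxy]-6-formyl-6-methylcyclohex-3-ene-1-carboxylate | O=C[C@]1(C)CC(O[Si](C)(C)C(C)(C)C)=C(O[Si](C)(C)C(C)(C)C)C[C@H]1C(=O)OCC
F3 | step 3 | ethyl (1R,6S)-3,4-bis[(tert-butyldimethylsilyl)oxy]-6-ethenyl-6-methylcyclohex-3-ene-1-carboxylate | C=C[C@]1(C)CC(O[Si](C)(C)C(C)(C)C)=C(O[Si](C)(C)C(C)(C)C)C[C@H]1C(=O)OCC
F4 | step 3 | (1R,6S)-3,4-bis[(tert-butyldimethylsilyl)oxy]-6-ethenyl-N-methoxy-N,6-dimethylcyclohex-3-ene-1-carboxamide | C=C[C@]1(C)CC(O[Si](C)(C)C(C)(C)C)=C(O[Si](C)(C)C(C)(C)C)C[C@H]1C(=O)N(C)OC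
F5 | step 8 | (1S,2R,4S,6R)-1-methyltricyclo[4.4.0.0^2,4]decane-5,8,9-trione | O=C1[C@H]2C[C@H]2[C@@]2(C)[C@H]1CC(=O)C(=O)C2
F6 | step 8 | ethyl (2Z)-2-[(1R,2R,4S,6R)-9-hydroxy-1-methyl-5-oxotricyclo[4.4.0.0^2,4]dec-9-en-8-ylidene]propanoate | O=C1[C@H]2C[C@H]2[C@@]2(C)[C@H]1C/C(=C(\C)C(=O)OCC)C(O)=C2
F7 | step 8 | 4-oxo-15-norchloranthalactone A, (1R,3S,5R,10R)-4-oxo-15-norlindena-7(11),8-dien-12,8-olide | O=C1[C@H]2C[C@H]2[C@@]2(C)[C@H]1CC1=C(C)C(=O)OC1=C2
F8 | step 9 | (1S,2R,4S,6S)-1-methyl-5-methylidene-8-oxotricyclo[4.4.0.0^2,4]dec-9-en-9-yl 2-(diethoxyphosphoryl)propanoate | C=C1[C@H]2C[C@H]2[C@@]2(C)[C@H]1CC(=O)C(OC(=O)C(C)P(=O)(OCC)OCC)=C2
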